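Ring A (C1–C5, C10; drimane numbering) is cut into its isoprene unit C2–C3–C4(CH3)2 and a ring B enone aldehyde. In that precursor C1 is a formyl group on the quaternary C10, and C5 is the γ-carbon of the C6=C7–C8=O enone. In one flask a prenyl phosphorus ylide olefinates C1 (bond C1–C2). Acid then turns the diene into a dimethylallyl cation, whose tertiary end C4 is captured by the dienol at C5 (bond C4–C5). This formal (3+3) annulation makes the gem-dimethyl quaternary carbon and the trans ring fusion. The surviving C8 ketone then directs the arylmethyl group to C9 and becomes the exocyclic methylene.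

Key step: step 4

Remark: decalin atoms carry drimane numbers (C11 = CH2 on C9, C12 = CH2 on C8); Ar = 2,3,6-trimethoxy-4-{[(triisopropylsilyl)oxy]methyl}phenyl; 2,3,5-trimethoxybenzaldehyde is taken as a catalogue compound.

Step 1
Reactants: 1 3-methylcyclohex-2-en-1-one; 2 hex-1-yne
Product: 4 (3S)-3-[(1E)-hex-1-en-1-yl]-3-methylcyclohexan-1-one, via hexenyl alane 3 (not isolated)
Conditions: 2, i-Bu2AlH, heptane, 55 °C; then 1, Cu(O2CC4H3S) (copper thiophene-2-carboxylate, monovalent copper, 10 mol %), chiral phosphinamine ligand Ph2PN[CH(CH3)(2-naphthyl)]2 (11 mol %), Et2O, −10 °C; aq. HCl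
Reagents that add atoms: none
Why: Copper-catalysed asymmetric conjugate addition of an alkenylalane (from syn-hydroalumination of the alkyne) to a β-substituted enone; the ligand enantiomer that directs attack to the enone face giving the S quaternary centre (C10) is used.

Step 2
Reactants: 4
Product: 5 (1S)-1-methyl-3-oxocyclohexane-1-carbaldehyde
Conditions: O3, CH2Cl2, −78 °C; then PPh3, −78 °C → rt
Reagents that add atoms: ozone, [O-][O+]=O
Why: Ozonolysis with reductive work-up cleaves the only C=C bond and leaves C1 as a non-enolisable aldehyde on C10; ketone and stereocentre are not touched.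

Step 3
Reactants: 5
Product: 6 (1S)-1-methyl-5-oxocyclohex-3-ene-1-carbaldehyde
Conditions: 2-iodoxybenzoic acid (IBX), DMSO/toluene, 70 °C
Reagents that add atoms: none
Why: IBX dehydrogenation of a ketone to its enone; only the C7/C6 side has the α- and β-hydrogens required, because the other α-carbon (C9) adjoins the quaternary C10 and the aldehyde has no α-hydrogen.

Step 4
Reactants: 6; 7 (3-methylbut-2-en-1-yl)triphenylphosphonium bromide
Product: 10 (4aR,8aR)-5,5,8a-trimethyl-4a,5,8,8a-tetrahydronaphthalen-2(1H)-one, via prenylidene phosphorane 8 (not isolated), via dienyl enone 9 (not isolated)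
Conditions: 7, KN(SiMe3)2, THF, 0 °C; 6, −78 → 0 °C; then CH2Cl2 (high dilution), CF3CO2H, 0 °C → rt
Reagents that add atoms: none
Why: Proposed new method: the allylic ylide first olefinates the aldehyde (Wittig reaction, C1=C2, either geometry serves); CF3CO2H then protonates the 1,3-diene at C1 to the dimethylallyl cation C2–C3–C4, which is captured at its tertiary end C4 by the γ-carbon C5 of the linear dienol of the enone, and loss of the O–H proton returns the enone. The closest known reaction types are the Wittig olefination and the allyl-cation-initiated cation–olefin cyclisation with an enol terminator; running both in one flask and using the free dienol of a cyclohexenone as terminator are the untested parts. Ring A closes as a six-membered ring, endo with respect to the allyl cation (C2=C3 stays inside the ring) and exo with respect to the dienol bond C5=C6. C10 comes from step 1, and the new centre C5 is set under thermodynamic control: in the acid the product re-forms the 5,7-dienol and is reprotonated at C5 on the face anti to the axial C10 methyl group, which gives the trans ring fusion. The step needs C5 to react and not C9 or C7: acid populates the linear dienol over the cross-conjugated enol, as in dienol ether formation from 4-en-3-one steroids, so C9 should stay unreactive, and a C7–C2 adduct would be a 1,5-diene that can still reach 10 by Cope rearrangement. The ylide should take the aldehyde and not the enone at −78 °C, and high dilution in the acid stage limits cationic oligomerisation.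

Step 5
Reactants: 11 2,3,5-trimethoxybenzaldehyde
Product: 12 (2,3,5-trimethoxyphenyl)methanol
Conditions: NaBH4, MeOH, 0 °C
Reagents that add atoms: none
Why: Hydride reduction of an aryl aldehyde to the benzylic alcohol.

Step 6
Reactants: 12
Product: 13 triisopropyl[(2,3,5-trimethoxyphenyl)methoxy]silane
Conditions: i-Pr3SiCl, imidazole, DMF, rt
Reagents that add atoms: chlorotriisopropylsilane, CC(C)[Si](Cl)(C(C)C)C(C)C
Why: Silylation of the primary alcohol; the bulky silyl ether should survive organolithium, hydrogenation, ylide, ceric and hydroxide steps.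

Step 7
Reactants: 13
Product: 15 2,3,6-trimethoxy-4-{[(triisopropylsilyl)oxy]methyl}benzaldehyde, via aryllithium 14 (not isolated)
Conditions: n-BuLi, THF, 0 °C; then DMF, −78 °C → rt; aq. NH4Cl
Reagents that add atoms: N,N-dimethylformamide, CN(C)C=O
Why: Directed ortho-metalation at the ring C–H between two methoxy groups (the most acidic site), then formylation; this puts the future C11 para to the protected hydroxymethyl group.

Step 8
Reactants: 10; 15
Product: 19 (4aS,8aS)-1-(Ar-methylidene)-5,5,8a-trimethyl-4a,5,8,8a-tetrahydronaphthalen-2(1H)-one, via lithium enolate 16 (not isolated), via lithium aldolate 17 (not isolated), via aldol mesylate 18 (not isolated)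
Conditions: LiN(i-Pr)2, THF, −78 °C; 15; then CH3SO2Cl, −78 → 0 °C; then DBU, rt
Reagents that add atoms: none
Why: Kinetic deprotonation of the enone at the α′ carbon C9 (cross-conjugated enolate), aldol addition to the aryl aldehyde and base-induced loss of methanesulfonate (aldol condensation); C9 and C11 become sp2, so no stereocentre is set here.

Step 9
Reactants: 19
Product: 20 (1R,4aS,8aS)-1-(Ar-methyl)-5,5,8a-trimethyloctahydronaphthalen-2(1H)-one
Conditions: H2 (4 atm), Pd/C, EtOAc, rt; then NaOMe (cat.), MeOH, rt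
Reagents that add atoms: none
Why: Heterogeneous hydrogenation saturates C2=C3, C6=C7 and C9=C11 and leaves ketone, arene and silyl ether; hydrogen should reach C9 from the face opposite the axial C10 methyl group, and methoxide equilibration secures the equatorial arylmethyl group at C9.

Step 10
Reactants: 20
Product: 21 triisopropyl[(2,3,5-trimethoxy-4-{[(1S,4aS,8aS)-5,5,8a-trimethyl-2-methylidenedecahydronaphthalen-1-yl]methyl}phenyl)methoxy]silane
Conditions: Ph3PCH3Br, KOt-Bu, toluene, 90 °C
Reagents that add atoms: methyltriphenylphosphonium bromide, C[P+](c1ccccc1)(c1ccccc1)c1ccccc1.[Br-]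
Why: Wittig methylenation of the hindered C8 ketone; the only epimerisable centre (C9) already has its thermodynamic configuration.

Step 11
Reactants: 21
Product: 22 3-methoxy-5-{[(triisopropylsilyl)oxy]methyl}-2-{[(1S,4aS,8aS)-5,5,8a-trimethyl-2-methylidenedecahydronaphthalen-1-yl]methyl}cyclohexa-2,5-diene-1,4-dione
Conditions: (NH4)2Ce(NO3)6, MeCN/H2O, 0 °C
Reagents that add atoms: water, O
Why: Ceric oxidative demethylation of the para-dimethoxy pair gives the p-quinone and keeps the third methoxy group as a vinylogous ester; the isolated exocyclic alkene should be inert at 0 °C.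

Step 12
Reactants: 22
Product: 23 3-hydroxy-5-{[(triisopropylsilyl)oxy]methyl}-2-{[(1S,4aS,8aS)-5,5,8a-trimethyl-2-methylidenedecahydronaphthalen-1-yl]methyl}cyclohexa-2,5-diene-1,4-dione
Conditions: NaOH (aq., 1 M), THF, 0 °C; then aq. HCl to pH 3
Reagents that add atoms: sodium hydroxide, [Na+].[OH-]
Why: Addition–elimination of hydroxide at the methoxy-bearing quinone carbon (hydrolysis of a vinylogous ester) gives the hydroxyquinone after acidification.

Step 13
Reactants: 23
Product: 24 tauranin
Conditions: Bu4NF, AcOH, THF, 0 °C → rt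
Reagents that add atoms: none
Why: Fluoride cleavage of the silyl ether, buffered with acetic acid so that the acidic hydroxyquinone and the exocyclic alkene are spared.

Compound list
1 | 3-methylcyclohex-2-en-1-one | CC1=CC(=O)CCC1 | starting material
2 | hex-1-yne | CCCCC#C | starting material
3 | (E)-hex-1-en-1-yl(diisobutyl)alane (hexenyl alane) | CCCC/C=C/[Al](CC(C)C)CC(C)C | intermediate (not isolated)
4 | (3S)-3-[(1E)-hex-1-en-1-yl]-3-methylcyclohexan-1-one | C[C@]1(/C=C/CCCC)CCCC(=O)C1 | intermediate
5 | (1S)-1-methyl-3-oxocyclohexane-1-carbaldehyde | C[C@]1(C=O)CCCC(=O)C1 | intermediate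
6 | (1S)-1-methyl-5-oxocyclohex-3-ene-1-carbaldehyde | C[C@]1(C=O)CC=CC(=O)C1 | intermediate
7 | (3-methylbut-2-en-1-yl)triphenylphosphonium bromide | CC(C)=CC[P+](c1ccccc1)(c1ccccc1)c1ccccc1.[Br-] | starting material
8 | (3-methylbut-2-en-1-ylidene)triphenylphosphorane (prenylidene phosphorane) | CC(C)=CC=P(c1ccccc1)(c1ccccc1)c1ccccc1 | intermediate (not isolated)
9 | (5S)-5-methyl-5-(4-methylpenta-1,3-dien-1-yl)cyclohex-2-en-1-one, E/Z mixture at C1=C2 (dienyl enone) | C[C@]1(C=CC=C(C)C)CC=CC(=O)C1 | intermediate (not isolated)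
10 | (4aR,8aR)-5,5,8a-trimethyl-4a,5,8,8a-tetrahydronaphthalen-2(1H)-one | C[C@]12CC=CC(C)(C)[C@@H]1C=CC(=O)C2 | intermediate
11 | 2,3,5-trimethoxybenzaldehyde | O=Cc1cc(OC)cc(OC)c1OC | starting material
12 | (2,3,5-trimethoxyphenyl)methanol | OCc1cc(OC)cc(OC)c1OC | intermediate
13 | triisopropyl[(2,3,5-trimethoxyphenyl)methoxy]silane | CC(C)[Si](OCc1cc(OC)cc(OC)c1OC)(C(C)C)C(C)C | intermediate
14 | (2,3,6-trimethoxy-4-{[(triisopropylsilyl)oxy]methyl}phenyl)lithium (aryllithium) | [Li]c1c(OC)cc(CO[Si](C(C)C)(C(C)C)C(C)C)c(OC)c1OC | intermediate (not isolated)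
15 | 2,3,6-trimethoxy-4-{[(triisopropylsilyl)oxy]methyl}benzaldehyde | O=Cc1c(OC)cc(CO[Si](C(C)C)(C(C)C)C(C)C)c(OC)c1OC | intermediate
16 | lithium enolate of 10 across C8=C9 | C[C@]12CC=CC(C)(C)[C@@H]1C=CC(O[Li])=C2 | intermediate (not isolated)
17 | lithium alkoxide of the C9 aldol adduct of 10 with 15, diastereomer mixture at C9 and C11 (lithium aldolate) | C[C@]12CC=CC(C)(C)[C@@H]1C=CC(=O)C2C(O[Li])c1c(OC)cc(CO[Si](C(C)C)(C(C)C)C(C)C)c(OC)c1OC | intermediate (not isolated)
18 | methanesulfonate of the same aldol adduct (aldol mesylate) | C[C@]12CC=CC(C)(C)[C@@H]1C=CC(=O)C2C(OS(C)(=O)=O)c1c(OC)cc(CO[Si](C(C)C)(C(C)C)C(C)C)c(OC)c1OC | intermediate (not isolated)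
19 | (4aS,8aS)-1-(Ar-methylidene)-5,5,8a-trimethyl-4a,5,8,8a-tetrahydronaphthalen-2(1H)-one, either geometry at C9=C11 | C[C@]12CC=CC(C)(C)[C@@H]1C=CC(=O)C2=Cc1c(OC)cc(CO[Si](C(C)C)(C(C)C)C(C)C)c(OC)c1OC | intermediate
20 | (1R,4aS,8aS)-1-(Ar-methyl)-5,5,8a-trimethyloctahydronaphthalen-2(1H)-one | C[C@]12CCCC(C)(C)[C@@H]1CCC(=O)[C@@H]2Cc1c(OC)cc(CO[Si](C(C)C)(C(C)C)C(C)C)c(OC)c1OC | intermediate
21 | triisopropyl[(2,3,5-trimethoxy-4-{[(1S,4aS,8aS)-5,5,8a-trimethyl-2-methylidenedecahydronaphthalen-1-yl]methyl}phenyl)methoxy]silane | C=C1CC[C@H]2C(C)(C)CCC[C@]2(C)[C@H]1Cc1c(OC)cc(CO[Si](C(C)C)(C(C)C)C(C)C)c(OC)c1OC | intermediate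
22 | 3-methoxy-5-{[(triisopropylsilyl)oxy]methyl}-2-{[(1S,4aS,8aS)-5,5,8a-trimethyl-2-methylidenedecahydronaphthalen-1-yl]methyl}cyclohexa-2,5-diene-1,4-dione | C=C1CC[C@H]2C(C)(C)CCC[C@]2(C)[C@H]1CC1=C(OC)C(=O)C(CO[Si](C(C)C)(C(C)C)C(C)C)=CC1=O | intermediate
23 | 3-hydroxy-5-{[(triisopropylsilyl)oxy]methyl}-2-{[(1S,4aS,8aS)-5,5,8a-trimethyl-2-methylidenedecahydronaphthalen-1-yl]methyl}cyclohexa-2,5-diene-1,4-dione | C=C1CC[C@H]2C(C)(C)CCC[C@]2(C)[C@H]1CC1=C(O)C(=O)C(CO[Si](C(C)C)(C(C)C)C(C)C)=CC1=O | intermediate
24 | tauranin, 3-hydroxy-5-(hydroxymethyl)-2-{[(1S,4aS,8aS)-5,5,8a-trimethyl-2-methylidenedecahydronaphthalen-1-yl]methyl}cyclohexa-2,5-diene-1,4-dione | C=C1CC[C@H]2C(C)(C)CCC[C@]2(C)[C@H]1CC1=C(O)C(=O)C(CO)=CC1=O | target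

Total step count: 13. Longest linear sequence: 10 steps (steps 1–4 and 8–13).

Steps most likely to fail

Step 4 (proposed new method). Ring closure may run through the wrong enol carbon (C9 or C7 in place of C5), the allyl cation may oligomerise, or the ring fusion may not equilibrate to trans. The fallback sets out from 6 and comes back at 10, with known reactions only. The Wittig reaction is run alone and the dienyl enone 9 is isolated. Dry HCl (CH2Cl2, −78 °C) adds across the diene to the allylic chloride (5S)-5-(2-chloro-4-methylpent-3-en-1-yl)-5-methylcyclohex-2-en-1-one F1. Pd(PPh3)4 (zerovalent palladium) and KOt-Bu in THF then join the thermodynamic dienolate to the allyl unit (intramolecular Tsuji–Trost alkylation). This gives either 10 or its C5 epimer directly (C5 to C4), or the bridged ketone 4-methyl-8-(2-methylprop-1-en-1-yl)bicyclo[2.2.2]oct-5-en-2-one F2 (C7 to C2). Heating F2 (o-dichlorobenzene, 180 °C) moves the allyl unit from C7 to C5 by Cope rearrangement, a path that cannot reach C9. Only the C8 epimer of F2 with the side chain over the C5=C6 bridge can rearrange. The product is the cis-fused dienone (4aS,8aR)-5,5,8a-trimethyl-4a,5,8,8a-tetrahydronaphthalen-2(1H)-one F3. NaOMe in MeOH equilibrates F3 at C5 through the dienolate to 10.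

Step 8. The aldol addition joins a hindered α′ enolate to a di-ortho-substituted benzaldehyde and may stall, or revert on mesylation. The fallback sets out from 15 and 10 and comes back at 20, replacing aldol condensation by enolate alkylation. Aldehyde 15 is reduced (NaBH4, MeOH) to (2,3,6-trimethoxy-4-{[(triisopropylsilyl)oxy]methyl}phenyl)methanol F4. F4 is converted (CBr4, PPh3, CH2Cl2, 0 °C) to {[4-(bromomethyl)-2,3,5-trimethoxyphenyl]methoxy}triisopropylsilane F5. The lithium enolate 16 is alkylated with F5 to (1R,4aS,8aS)-1-(Ar-methyl)-5,5,8a-trimethyl-4a,5,8,8a-tetrahydronaphthalen-2(1H)-one F6 (either C9 epimer serves). Hydrogenation and methoxide equilibration as in step 9 give 20.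

Step 12. Hydroxide may add at the unsubstituted quinone carbon, or trigger redox tautomerisation of the alkyl quinone, in place of clean methoxy exchange. The fallback sets out from 22 and comes back at 23 and makes no new compound. The methyl group is removed by SN2 attack of iodide at carbon (LiI, 2,6-lutidine, EtOAc, 60 °C; then dilute citric acid), a non-hydrolytic dealkylation of the vinylogous ester.

Further compounds
F1 | step 4 | (5S)-5-(2-chloro-4-methylpent-3-en-1-yl)-5-methylcyclohex-2-en-1-one, both epimers at the chloride carbon | C[C@]1(CC(Cl)C=C(C)C)CC=CC(=O)C1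
F2 | step 4 | 4-methyl-8-(2-methylprop-1-en-1-yl)bicyclo[2.2.2]oct-5-en-2-one, bridgeheads as in the SMILES, both C8 epimers | C[C@]12CC(C=C(C)C)[C@H](C=C1)C(=O)C2
F3 | step 4 | (4aS,8aR)-5,5,8a-trimethyl-4a,5,8,8a-tetrahydronaphthalen-2(1H)-one | C[C@]12CC=CC(C)(C)[C@H]1C=CC(=O)C2
F4 | step 8 | (2,3,6-trimethoxy-4-{[(triisopropylsilyl)oxy]methyl}phenyl)methanol | OCc1c(OC)cc(CO[Si](C(C)C)(C(C)C)C(C)C)c(OC)c1OC
F5 | step 8 | {[4-(bromomethyl)-2,3,5-trimethoxyphenyl]methoxy}triisopropylsilane | BrCc1c(OC)cc(CO[Si](C(C)C)(C(C)C)C(C)C)c(OC)c1OC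
F6 | step 8 | (1R,4aS,8aS)-1-(Ar-methyl)-5,5,8a-trimethyl-4a,5,8,8a-tetrahydronaphthalen-2(1H)-one | C[C@]12CC=CC(C)(C)[C@@H]1C=CC(=O)[C@@H]2Cc1c(OC)cc(CO[Si](C(C)C)(C(C)C)C(C)C)c(OC)c1OC
F0 | step 12 | none | none
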